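Amounts first, since you asked for a quick number and your hunch is that the over-reaction product peaks and falls inside the window.

- green: free monomer 0.10 M; initiator 0.67 mM; run made earlier
- flask: free monomer 0.067 M; initiator 0.67 mM; time 30 h

green run (percent of the free monomer charged)

| time / h | over-reaction product / % | monomer in chains / % |
|---|---|---|
| 1.33 | 0.2 | 5.9 |
| 2.50 | 3.3 | 6.1 |
| 4.00 | 3.1 | 5.0 |
| 5.00 | 5.4 | 5.4 |
| 6.00 | 5.5 | 5.3 |

(each reading ± 0.5 percentage points)

1. the moment within 30 h at which there is most over-reaction product
2. the amount of over-reaction product, in percent of the free monomer charged, at that time

Take the green run. Across these readings monomer in chains averages 5.54% of the charge, while the over-reaction product reaches 5.5% by 6.00 h. Follow one unit in a chain and treat its loss as proportional to what stands there. Divide the standing amount by the product made per hour and multiply by ln(2). That gives 4.19 h, the half-life of a monomer in chains, a reading that carries the scatter of 0.5 percentage points.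

Now hold it against the window. The 30 h allowed are 7.16 such half-lives, so most units that enter chains early turn to product inside it. The green product shows no fall beyond its scatter, so expect the top at the end of the window, against your hunch. The half-life gives this shape but no amount, so for the amount I stand on the forecast: “the maximum falls at the end of the window”, at 30 h, with 17%.

The flask gives 17.7% at 30.0 h, and both forecast values lie inside their margins.

    2 growing radical → dead chain (k = 1.00 × 10⁸ /M/s)
    initiator → 2 initiating radical (k = 9.55 × 10⁻⁶ /s)
    2 free monomer → homo dimer (k = 0.00623 /M/s)
    free monomer ⇌ dormant form (K = 2.33, k = 4.56 × 10⁻⁵ /s)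
    monomer in chains → over-reaction product (k = 4.48 × 10⁻⁵ /s)
    free monomer + initiating radical → growing radical + monomer in chains (k = 4.73 × 10⁵ /M/s)
    free monomer + growing radical → monomer in chains + growing radical, rate k7*[growing radical]*[free monomer] (k = 6190 /M/s)

At that moment this flask still holds 1.11% as monomer in chains. With the half-life of 4.19 h, that amount passes to product at 0.123 mM/h, so the curve is still climbing at the edge. The neighbour flask with 1.7 × 10⁻⁴ M of initiator holds 0.732% in chains at 30.0 h, which by the same half-life feeds 0.0812 mM/h into its 9.96% of product.

All runs are calculated with made-up constants.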